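**Plan**

1. Retrosynthesis: cut C1–Br and C1–C2 first (C2 is carried as a lactone carbonyl), then the C5a–C6 bond of the bromocyclohexane, then the C5=C6 alkene and the ester C–O of a seven-membered lactone, and last C3–C4 of the acid fragment.
2. Forward: an allylsilane acid (Ireland–Claisen) is esterified with (S)-linalool; after epoxidation, ring-closing metathesis closes the oxepinone first; the epoxide becomes a vicinal dibromide whose bromonium ion is captured by the ring allylsilane to close the cyclohexane last; the lactone carbonyl is then turned into CH–CH2Br.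
3. Stereochemistry: C9a is the linalool stereocentre (chiral pool: linalool C2–C8 and its three methyls become C5a, C9a, C9, C8, C7, C6 and their methyls). C7 comes from a Shi epoxidation followed by one inversion. C5a is set by anti-SE2′ relay from a C–Si centre, itself made from (S)-but-3-yn-2-ol by Ireland–Claisen chirality transfer. C2 is set by hydroboration anti to the C9a methyl.
4. Enabling feature: the equatorial Br at C7 beside the gem-dimethyl C6 and the C5a–H is the anti-addition pattern of a bromonium ion opened at its tertiary carbon. In the oxepene, C5a is homoallylic to C3=C4 and C2 can be a lactone carbonyl, so an allylsilane (Si on C4) can deliver C5a as the nucleophile and the alkene can then be moved from C4=C5 to C3=C4 by conjugation.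

Key step: step 8

Remark on numbering: bicyclic compounds use benzo[b]oxepine numbering (O1, C2–C5, C5a, C6–C9, C9a); monocyclic lactones use oxepin-2-one numbering (O1, C2–C7), so lactone C6 and C7 become C5a and C9a.

Assumption: the carbon alpha to the carbonyl of the allylsilane fragment (C2 of the acid, C3 of the lactones) is carried as a mixture of epimers because it becomes sp2 in step 8; its SMILES leave this centre, and the ketene acetal geometry of 4, undefined.

**Route**

Step 1
Reactants: 1 (S)-but-3-yn-2-ol
Product: 2 (S,E)-4-[dimethyl(phenyl)silyl]but-3-en-2-ol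
Conditions: PhMe2SiH, Pt(dvds) (Karstedt catalyst, 0.2 mol %), P(t-Bu)3, THF, 23 °C
Reagents that add atoms: dimethyl(phenyl)silane (C[SiH](C)c1ccccc1)
Why: Pt(0)-catalysed alkyne hydrosilylation is a syn addition that should place silicon on the terminal carbon and give the (E)-vinylsilane without touching the carbinol stereocentre.

Step 2
Reactants: 2 (S,E)-4-[dimethyl(phenyl)silyl]but-3-en-2-ol
Product: 3 (S,E)-4-[dimethyl(phenyl)silyl]but-3-en-2-yl propanoate
Conditions: EtCOCl, pyridine, DMAP (cat.), CH2Cl2, 0 °C
Reagents that add atoms: propanoyl chloride (CCC(Cl)=O)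
Why: Standard DMAP-catalysed acylation of a secondary alcohol; the stereocentre is not involved.

Step 3
Reactants: 3 (S,E)-4-[dimethyl(phenyl)silyl]but-3-en-2-yl propanoate
Product: 6 (3R,4E)-3-[dimethyl(phenyl)silyl]-2-methylhex-4-enoic acid, via silyl ketene acetal 4 (not isolated), via trimethylsilyl ester 5 (not isolated)
Conditions: LDA, TMSCl (internal quench), THF, −78 → 60 °C; then H2O (pH 4 buffer)
Reagents that add atoms: none
Why: Ireland–Claisen rearrangement through a chair with the carbinol methyl equatorial should transfer the (S)-carbinol centre suprafacially into the (3R) C–Si centre and an (E)-propenyl group; the C2 epimer ratio follows the ketene acetal geometry and does not matter.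

Step 4
Reactants: 6 (3R,4E)-3-[dimethyl(phenyl)silyl]-2-methylhex-4-enoic acid; 7 (S)-(+)-linalool
Product: 10 (3S)-3,7-dimethylocta-1,6-dien-3-yl (3R,4E)-3-[dimethyl(phenyl)silyl]-2-methylhex-4-enoate, via acid chloride 8 (not isolated), via lithium linaloolate 9 (not isolated)
Conditions: 6, 1-chloro-N,N,2-trimethylprop-1-en-1-amine (Ghosez reagent), CH2Cl2, 0 → 23 °C; 7, n-BuLi, THF, −78 °C; then 8, −78 → 0 °C
Reagents that add atoms: none
Why: Acylation of a lithium tert-alkoxide by an acid chloride made under neutral conditions is the dependable esterification of a hindered tertiary allylic alcohol; the linalool centre (future C9a) is untouched, and any ketene pathway would only scramble the irrelevant C2.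

Step 5
Reactants: 10 (3S)-3,7-dimethylocta-1,6-dien-3-yl (3R,4E)-3-[dimethyl(phenyl)silyl]-2-methylhex-4-enoate
Product: 11 (3S)-5-[(2R)-3,3-dimethyloxiran-2-yl]-3-methylpent-1-en-3-yl (3R,4E)-3-[dimethyl(phenyl)silyl]-2-methylhex-4-enoate
Conditions: D-fructose-derived Shi ketone (0.3 equiv), Oxone, K2CO3, n-Bu4NHSO4, MeCN–DMM / aq. borate–EDTA buffer (pH 10.5), 0 °C
Reagents that add atoms: potassium peroxymonosulfate ([K+].[O-]S(=O)(=O)OO)
Why: Shi asymmetric epoxidation should act fastest on the electron-rich trisubstituted alkene (the vinyl group and the hindered allylsilane alkene are slower), and the spiro transition state of the fructose-derived dioxirane is expected to give the (R)-epoxide; this masks the alkene for step 6 and carries the future C7 configuration.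

Step 6
Reactants: 11 (3S)-5-[(2R)-3,3-dimethyloxiran-2-yl]-3-methylpent-1-en-3-yl (3R,4E)-3-[dimethyl(phenyl)silyl]-2-methylhex-4-enoate
Product: 12 (4R,7S)-7-{2-[(2R)-3,3-dimethyloxiran-2-yl]ethyl}-4-[dimethyl(phenyl)silyl]-3,7-dimethyl-4,7-dihydrooxepin-2(3H)-one
Conditions: Hoveyda–Grubbs II (10 mol %), toluene (0.002 M), 80 °C, argon sparge
Reagents that add atoms: none
Why: Ring-closing metathesis between the linalyl vinyl group and the propenyl group should close the seven-membered lactone with loss of propene, helped by the quaternary C7; the ring enforces the cis alkene and no stereocentre is touched.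

Step 7
Reactants: 12 (4R,7S)-7-{2-[(2R)-3,3-dimethyloxiran-2-yl]ethyl}-4-[dimethyl(phenyl)silyl]-3,7-dimethyl-4,7-dihydrooxepin-2(3H)-one
Product: 13 (4R,7S)-7-[(3S)-3,4-dibromo-4-methylpentyl]-4-[dimethyl(phenyl)silyl]-3,7-dimethyl-4,7-dihydrooxepin-2(3H)-one
Conditions: Ph3PBr2 (preformed, 1.05 equiv), CH2Cl2, 0 → 23 °C
Reagents that add atoms: dibromotriphenylphosphorane (BrP(Br)(c1ccccc1)(c1ccccc1)c1ccccc1)
Why: Conversion of an epoxide into a vicinal dibromide by P–O activation and two bromide deliveries; whichever carbon is attacked first, the secondary carbon is inverted exactly once and the tertiary one is not stereogenic, so the (R)-epoxide should give the (S)-bromide.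

Step 8
Reactants: 13 (4R,7S)-7-[(3S)-3,4-dibromo-4-methylpentyl]-4-[dimethyl(phenyl)silyl]-3,7-dimethyl-4,7-dihydrooxepin-2(3H)-one
Product: 15 (5aS,7S,9aS)-7-bromo-3,6,6,9a-tetramethyl-5a,6,7,8,9,9a-hexahydrobenzo[b]oxepin-2(5H)-one, via deconjugated lactone 14 (not isolated)
Conditions: AgOCOCF3 (1.5 equiv), 2,6-di-tert-butyl-4-methylpyridine, CH2Cl2–MeNO2 (1:1), −40 → 0 °C, dark; filter; then DBU, CH2Cl2, 23 °C
Reagents that add atoms: none
Why: Proposed new method: Ag(I) should abstract the tertiary bromide of 13 with anchimeric help from the neighbouring C–Br, giving a configurationally defined bromonium ion whose tertiary carbon is attacked by lactone C6 (the γ-carbon of the ring allylsilane); the β-silyl cation loses silicon to trifluoroacetate to give 14, and DBU then moves the alkene into conjugation (14 → 15), which puts the hydrogen on C5 and the alkene at C3=C4. The closest known reaction types are bromonium-initiated cation–olefin cyclisation, enantiospecific bromonium generation from bromohydrin derivatives, allylsilane-terminated cation cyclisation and Ag(I)-promoted SN1 alkylation of silyl-activated π-nucleophiles. The cyclohexane closes in a six-membered mode that is endo with respect to the bromonium ion (attack at its tertiary carbon, both carbons end in the ring) and exo with respect to the alkene, through a chair in which opening is anti-periplanar, so Br ends equatorial. C7 keeps the configuration set in steps 5 and 7 because its C–Br bond is never broken, and C5a is set by anti-SE2′ attack on the alkene face opposite the C–Si bond, which is the face carrying the lactone C7 methyl and so gives the trans ring fusion with that methyl axial. The step needs ionisation of C–Br and not of the tertiary allylic lactone C–O (a halophilic, non-oxophilic promoter and trifluoroacetate as a weakly Lewis acidic silicon sink), attack at the tertiary bromonium carbon (Markovnikov and ring size) and attack by C6 and not C5 (β-silicon effect).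

Step 9
Reactants: 15 (5aS,7S,9aS)-7-bromo-3,6,6,9a-tetramethyl-5a,6,7,8,9,9a-hexahydrobenzo[b]oxepin-2(5H)-one
Product: 16 (5aS,7S,9aS)-7-bromo-3,6,6,9a-tetramethyl-2-methylidene-2,5,5a,6,7,8,9,9a-octahydrobenzo[b]oxepine
Conditions: Cp2TiMe2 (3 equiv), toluene, 70 °C, dark; filtration through basic alumina
Reagents that add atoms: dimethyltitanocene ([CH3-].[CH3-].[Ti+4].c1cc[cH-]c1.c1cc[cH-]c1)
Why: Petasis methylenation should convert the lactone carbonyl into the exocyclic enol ether under non-acidic conditions that tolerate the alkyl bromide; no stereocentre is involved.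

Step 10
Reactants: 16 (5aS,7S,9aS)-7-bromo-3,6,6,9a-tetramethyl-2-methylidene-2,5,5a,6,7,8,9,9a-octahydrobenzo[b]oxepine
Product: 18 [(2R,5aS,7S,9aS)-7-bromo-3,6,6,9a-tetramethyl-2,5,5a,6,7,8,9,9a-octahydrobenzo[b]oxepin-2-yl]methanol, via alkylborane 17 (not isolated)
Conditions: 9-BBN, THF, 0 → 23 °C; then NaOH, 30% H2O2, 0 °C
Reagents that add atoms: hydrogen peroxide (OO)
Why: Hydroboration–oxidation of the enol ether should place boron on the terminal CH2 (β to oxygen) and deliver hydrogen to C2 from the face opposite the axial C9a methyl, setting (2R) with CH2OH cis to that methyl; the trisubstituted ring alkene is much slower, and cold oxidation should precede β-elimination of the β-alkoxyborane.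

Step 11
Reactants: 18 [(2R,5aS,7S,9aS)-7-bromo-3,6,6,9a-tetramethyl-2,5,5a,6,7,8,9,9a-octahydrobenzo[b]oxepin-2-yl]methanol
Product: 19 palisadin B
Conditions: CBr4, PPh3, 2,6-lutidine (cat.), CH2Cl2, 0 °C
Reagents that add atoms: tetrabromomethane (BrC(Br)(Br)Br)
Why: Appel reaction at the unhindered primary carbinol (SN2 at CH2) should give the bromide without touching any stereocentre.

**Compound list**

1 | (S)-but-3-yn-2-ol | C[C@@H](C#C)O | starting material
2 | (S,E)-4-[dimethyl(phenyl)silyl]but-3-en-2-ol | C[C@@H](/C=C/[Si](C)(C)c1ccccc1)O | intermediate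
3 | (S,E)-4-[dimethyl(phenyl)silyl]but-3-en-2-yl propanoate | CCC(=O)O[C@@H](C)/C=C/[Si](C)(C)c1ccccc1 | intermediate
4 | trimethylsilyl ketene acetal of 3 (C=C geometry left open) | CC=C(O[Si](C)(C)C)O[C@@H](C)/C=C/[Si](C)(C)c1ccccc1 | intermediate (not isolated)
5 | trimethylsilyl (3R,4E)-3-[dimethyl(phenyl)silyl]-2-methylhex-4-enoate | C/C=C/[C@@H]([Si](C)(C)c1ccccc1)C(C)C(=O)O[Si](C)(C)C | intermediate (not isolated)
6 | (3R,4E)-3-[dimethyl(phenyl)silyl]-2-methylhex-4-enoic acid (C2 epimers) | C/C=C/[C@@H]([Si](C)(C)c1ccccc1)C(C)C(=O)O | intermediate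
7 | (S)-(+)-linalool, (3S)-3,7-dimethylocta-1,6-dien-3-ol | C=C[C@@](C)(O)CCC=C(C)C | starting material
8 | (3R,4E)-3-[dimethyl(phenyl)silyl]-2-methylhex-4-enoyl chloride | C/C=C/[C@@H]([Si](C)(C)c1ccccc1)C(C)C(Cl)=O | intermediate (not isolated)
9 | lithium (3S)-3,7-dimethylocta-1,6-dien-3-olate | [Li+].[O-][C@](C)(C=C)CCC=C(C)C | intermediate (not isolated)
10 | (3S)-3,7-dimethylocta-1,6-dien-3-yl (3R,4E)-3-[dimethyl(phenyl)silyl]-2-methylhex-4-enoate | C/C=C/[C@@H]([Si](C)(C)c1ccccc1)C(C)C(=O)O[C@](C)(C=C)CCC=C(C)C | intermediate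
11 | (3S)-5-[(2R)-3,3-dimethyloxiran-2-yl]-3-methylpent-1-en-3-yl (3R,4E)-3-[dimethyl(phenyl)silyl]-2-methylhex-4-enoate | C/C=C/[C@@H]([Si](C)(C)c1ccccc1)C(C)C(=O)O[C@](C)(C=C)CC[C@H]2OC2(C)C | intermediate
12 | (4R,7S)-7-{2-[(2R)-3,3-dimethyloxiran-2-yl]ethyl}-4-[dimethyl(phenyl)silyl]-3,7-dimethyl-4,7-dihydrooxepin-2(3H)-one | CC1C(=O)O[C@@](C)(CC[C@H]2OC2(C)C)C=C[C@H]1[Si](C)(C)c3ccccc3 | intermediate
13 | (4R,7S)-7-[(3S)-3,4-dibromo-4-methylpentyl]-4-[dimethyl(phenyl)silyl]-3,7-dimethyl-4,7-dihydrooxepin-2(3H)-one | CC1C(=O)O[C@@](C)(CC[C@H](Br)C(C)(C)Br)C=C[C@H]1[Si](C)(C)c2ccccc2 | intermediate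
14 | (5aS,7S,9aS)-7-bromo-3,6,6,9a-tetramethyl-5a,6,7,8,9,9a-hexahydrobenzo[b]oxepin-2(3H)-one (C3 epimers) | CC1C=C[C@H]2C(C)(C)[C@@H](Br)CC[C@]2(C)OC1=O | intermediate (not isolated)
15 | (5aS,7S,9aS)-7-bromo-3,6,6,9a-tetramethyl-5a,6,7,8,9,9a-hexahydrobenzo[b]oxepin-2(5H)-one | CC1=CC[C@H]2C(C)(C)[C@@H](Br)CC[C@]2(C)OC1=O | intermediate
16 | (5aS,7S,9aS)-7-bromo-3,6,6,9a-tetramethyl-2-methylidene-2,5,5a,6,7,8,9,9a-octahydrobenzo[b]oxepine | CC1=CC[C@H]2C(C)(C)[C@@H](Br)CC[C@]2(C)OC1=C | intermediate
17 | 9-{[(2S,5aS,7S,9aS)-7-bromo-3,6,6,9a-tetramethyl-2,5,5a,6,7,8,9,9a-octahydrobenzo[b]oxepin-2-yl]methyl}-9-borabicyclo[3.3.1]nonane (same spatial arrangement at C2 as 18) | CC1=CC[C@H]2C(C)(C)[C@@H](Br)CC[C@]2(C)O[C@H]1CB3C4CCCC3CCC4 | intermediate (not isolated)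
18 | [(2R,5aS,7S,9aS)-7-bromo-3,6,6,9a-tetramethyl-2,5,5a,6,7,8,9,9a-octahydrobenzo[b]oxepin-2-yl]methanol | CC1=CC[C@H]2C(C)(C)[C@@H](Br)CC[C@]2(C)O[C@H]1CO | intermediate
19 | palisadin B, (2R,5aS,7S,9aS)-7-bromo-2-(bromomethyl)-3,6,6,9a-tetramethyl-2,5,5a,6,7,8,9,9a-octahydrobenzo[b]oxepine | CC1=CC[C@H]2C(C)(C)[C@@H](Br)CC[C@]2(C)O[C@H]1CBr | target

**Step count and risks**

Total step count: 11. Longest linear sequence: 11 steps (1 → 19); linalool 7 enters at step 4.

Steps most likely to fail:

Step 8 (Proposed new method). Silicon may be lost together with opening of the lactone C–O bond (a vinylogous Peterson-type fragmentation), the bromonium ion may be captured by trifluoroacetate, or the wrong alkene face may be attacked, giving a cis ring fusion. The fallback uses known chemistry and sets out from 13. Zinc dust in AcOH–THF should remove both bromines and return the trisubstituted alkene, (4R,7S)-4-[dimethyl(phenyl)silyl]-3,7-dimethyl-7-(4-methylpent-3-en-1-yl)-4,7-dihydrooxepin-2(3H)-one F1. Classical bromonium-initiated cation–olefin cyclisation of F1 with 2,4,4,6-tetrabromocyclohexa-2,5-dienone in MeNO2 at 0 °C should then give 14. C7 would now be fixed by the chair and anti-periplanar opening (substrate control) and not by a preset centre. DBU converts 14 into 15, where the route is rejoined.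

Step 6. Initiation may be slow and oligomerisation may take over, because the ester prefers its s-trans conformer and both alkenes are hindered.

Step 10. Facial selectivity in the hydroboration may be poor, the β-alkoxyborane may undergo β-elimination with ring opening, and the enol ether 16 may be lost to traces of acid. The fallback replaces steps 9–11 and sets out from 15. Addition of bromomethyllithium (CH2Br2, n-BuLi, THF, −90 °C) should give the lactol (5aS,7S,9aS)-7-bromo-2-(bromomethyl)-3,6,6,9a-tetramethyl-2,5,5a,6,7,8,9,9a-octahydrobenzo[b]oxepin-2-ol F2. Ionic reduction (Et3SiH, TMSOTf, CH2Cl2–MeCN, −40 °C) through the cyclic oxocarbenium ion, with hydride delivered anti to the C9a methyl, should give 19 directly, where the route is rejoined.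

**Further compounds**

F1 | step 8 | (4R,7S)-4-[dimethyl(phenyl)silyl]-3,7-dimethyl-7-(4-methylpent-3-en-1-yl)-4,7-dihydrooxepin-2(3H)-one | CC1C(=O)O[C@@](C)(CCC=C(C)C)C=C[C@H]1[Si](C)(C)c2ccccc2
F2 | step 10 | (5aS,7S,9aS)-7-bromo-2-(bromomethyl)-3,6,6,9a-tetramethyl-2,5,5a,6,7,8,9,9a-octahydrobenzo[b]oxepin-2-ol (C2 anomers) | CC1=CC[C@H]2C(C)(C)[C@@H](Br)CC[C@]2(C)OC1(O)CBr
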